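**Plan**

- Target: (2S)-5,7-dihydroxy-4'-methoxy-6-prenylflavanone. Numbering: O1, C2, C3, C4, C4a, C5–C8, C8a; ring A is the phloroglucinol ring, ring B the anisyl ring, ring C the pyranone.
- Retrosynthesis cuts, in order: the two O–MOM bonds; the C4–C4a bond of ring C (ketone carbon to aryl carbon); the O1–C2 ether bond; the C6–prenyl bond. The chiral C3 unit goes back to a β-keto ester.
- Forward: ring A is carried from phloroglucinol (two MOM ethers, one TIPS ether), prenylated between the MOM ethers, unmasked and brominated. The O1–C2–C3–C4 chain is attached by Mitsunobu etherification. Ring C then closes by Br–Li exchange at C4a and attack on the C4 amide carbonyl, so two electrophilic carbons are joined after polarity reversal at C4a.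
- Enabling feature: in ring A, O1 (on C8a) lies para to the prenyl carbon C6, and the oxygens on C5 and C7 flank C6. The open aryl ether is therefore symmetric about the C8a···C6 axis, C4a and C8 are equivalent, and closure at the one brominated carbon can only give the 6-prenyl isomer. The two oxygens flanking C4a also stabilise the carbanion.
- The closure uses no acid and holds the ketone as a lithium hemiaminal until the cold quench. This protects the ionisable p-methoxybenzylic C2–O1 bond, the base-labile flavanone and the prenyl group.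
- Stereochemistry: C2 is set as the (R)-carbinol by asymmetric transfer hydrogenation and inverted to (S) in the Mitsunobu step; no later step touches it.

Key step: step 9

Remark: the sense of induction in step 6 is assigned by analogy with aryl methyl ketones and would be checked on 10 before going on.

**Route**

Step 1
Reactants: 1 benzene-1,3,5-triol (phloroglucinol)
Product: 2 3,5-bis(methoxymethoxy)phenol
Conditions: MOMCl (2.0 equiv), i-Pr2NEt, DMF, 0 °C to rt; chromatography
Reagents that add atoms: chloromethyl methyl ether, COCCl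
Why: Williamson-type O-alkylation caps two of the three equivalent phenols, and the bis-ether should be separable from the mono- and tris-ethers formed alongside, which can be recycled.

Step 2
Reactants: 2 3,5-bis(methoxymethoxy)phenol
Product: 3 [3,5-bis(methoxymethoxy)phenoxy]tri(propan-2-yl)silane
Conditions: TIPSCl, imidazole, DMF, rt
Reagents that add atoms: chlorotri(propan-2-yl)silane, CC(C)[Si](Cl)(C(C)C)C(C)C
Why: standard silylation of the free phenol gives a bulky silyl ether that resists n-BuLi and does not direct metalation, so the carbon between the two MOM ethers stays the only activated site.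

Step 3
Reactants: 3 [3,5-bis(methoxymethoxy)phenoxy]tri(propan-2-yl)silane; 4 1-bromo-3-methylbut-2-ene (prenyl bromide)
Product: 6 [3,5-bis(methoxymethoxy)-4-(3-methylbut-2-en-1-yl)phenoxy]tri(propan-2-yl)silane, via aryllithium 5 (not isolated)
Conditions: n-BuLi (1.1 equiv), THF, 0 °C; then 4, −78 °C to rt
Reagents that add atoms: none
Why: directed ortho-metalation should occur at the carbon flanked by both MOM ethers (cooperative chelation), and the aryllithium is then alkylated in SN2 fashion at the primary carbon of the allylic bromide.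

Step 4
Reactants: 6 [3,5-bis(methoxymethoxy)-4-(3-methylbut-2-en-1-yl)phenoxy]tri(propan-2-yl)silane
Product: 7 3,5-bis(methoxymethoxy)-4-(3-methylbut-2-en-1-yl)phenol
Conditions: TBAF, THF, 0 °C; aq. NH4Cl
Reagents that add atoms: none
Why: fluoride cleaves the aryl silyl ether and leaves the MOM acetals and the alkene untouched, freeing the one oxygen that lies para to the prenyl group.

Step 5
Reactants: 7 3,5-bis(methoxymethoxy)-4-(3-methylbut-2-en-1-yl)phenol
Product: 8 2-bromo-3,5-bis(methoxymethoxy)-4-(3-methylbut-2-en-1-yl)phenol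
Conditions: NBS (1.0 equiv), CH2Cl2, −78 °C to −40 °C
Reagents that add atoms: N-bromosuccinimide, O=C1CCC(=O)N1Br
Why: electrophilic aromatic bromination ortho to the free phenol, where the two open ring positions are equivalent and the trioxygenated ring is far more nucleophilic than the trisubstituted alkene, so one equivalent at low temperature should give the monobromide.

Step 6
Reactants: 9 ethyl 3-(4-methoxyphenyl)-3-oxopropanoate
Product: 10 ethyl (3R)-3-hydroxy-3-(4-methoxyphenyl)propanoate
Conditions: RuCl(p-cymene)[(R,R)-TsDPEN] (1 mol %), HCO2H–Et3N, 40 °C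
Reagents that add atoms: none
Why: asymmetric transfer hydrogenation of the aryl ketone, in which the chiral Ru–H/N–H catalyst delivers hydride to one carbonyl face (arene–aryl contact in the six-membered transition state) and the (R,R)-ligand is expected to give the (R)-carbinol.

Step 7
Reactants: 10 ethyl (3R)-3-hydroxy-3-(4-methoxyphenyl)propanoate
Product: 11 (3R)-3-hydroxy-N-methoxy-3-(4-methoxyphenyl)-N-methylpropanamide
Conditions: MeNHOMe·HCl, i-PrMgCl (excess), THF, −20 °C to 0 °C
Reagents that add atoms: N,O-dimethylhydroxylamine hydrochloride, CNOC.Cl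
Why: aminolysis of the ester by the chloromagnesium amide formed in the flask, run cold so that the magnesium alkoxide does not undergo retro-aldol cleavage, with the carbinol centre not involved.

Step 8
Reactants: 8 2-bromo-3,5-bis(methoxymethoxy)-4-(3-methylbut-2-en-1-yl)phenol; 11 (3R)-3-hydroxy-N-methoxy-3-(4-methoxyphenyl)-N-methylpropanamide
Product: 12 (3S)-3-[2-bromo-3,5-bis(methoxymethoxy)-4-(3-methylbut-2-en-1-yl)phenoxy]-N-methoxy-3-(4-methoxyphenyl)-N-methylpropanamide
Conditions: PPh3, DIAD, toluene, 0 °C to rt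
Reagents that add atoms: none
Why: Mitsunobu reaction, in which the acidic ortho-bromophenol displaces the oxyphosphonium group by SN2 with inversion ((R)-carbinol to (S)-ether), while the non-polar solvent and low temperature are chosen to hold back ionisation at the p-methoxybenzylic carbon.

Step 9
Reactants: 12 (3S)-3-[2-bromo-3,5-bis(methoxymethoxy)-4-(3-methylbut-2-en-1-yl)phenoxy]-N-methoxy-3-(4-methoxyphenyl)-N-methylpropanamide
Product: 15 (2S)-5,7-bis(methoxymethoxy)-2-(4-methoxyphenyl)-6-(3-methylbut-2-en-1-yl)-2,3-dihydro-4H-chromen-4-one, via aryllithium 13 (not isolated), via lithium hemiaminal 14 (not isolated)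
Conditions: t-BuLi (2.1 equiv), THF, −78 °C; then sat. aq. NH4Cl, −78 °C to rt
Reagents that add atoms: none
Why: t-BuLi exchanges the C4a bromine for lithium faster than it deprotonates or adds to the amide, and aryllithium 13, held by the flanking OMOM and ether oxygens, attacks the N-methoxy-N-methylamide carbonyl to give the chelated lithium hemiaminal 14, which releases the ketone only on protonation. The closest known reaction type is the Parham cyclization of an ortho-halo aryl ether onto a tethered N-methoxy-N-methylamide to give a chroman-4-one; in polarity terms two electrophilic carbons (C–Br and C=O) are joined after reversal at C4a. Ring C closes in the 6-exo-trig mode. No stereocentre survives from the step, since the hemiaminal carbon of 14 becomes the planar C4 carbonyl, and C2 is preserved because no acid is present and the ketone never meets base. The step needs chemoselectivity for Br–Li exchange over α-deprotonation (which would expel the aryloxide by E1cB) and over carbonyl attack by t-BuLi, and this is secured by the speed of exchange with the hindered reagent at −78 °C and by intramolecular delivery through a six-membered transition state. Regioselectivity is fixed by the substrate, because C4a and C8 were equivalent before bromination and the single bromine marks the only carbon that can react.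

Step 10
Reactants: 15 (2S)-5,7-bis(methoxymethoxy)-2-(4-methoxyphenyl)-6-(3-methylbut-2-en-1-yl)-2,3-dihydro-4H-chromen-4-one
Product: 16 (2S)-5,7-dihydroxy-2-(4-methoxyphenyl)-6-(3-methylbut-2-en-1-yl)-2,3-dihydro-4H-chromen-4-one
Conditions: HCl (1.25 M in MeOH), rt
Reagents that add atoms: none
Why: acid-catalysed acetal exchange with methanol removes both MOM groups (the C5 ether fastest, being peri to the carbonyl), and dilute acid at room temperature, stopped at full conversion, should leave the trisubstituted alkene, the 4'-methyl ether and the C2–O1 bond intact.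

**Compound list**

1 | benzene-1,3,5-triol (phloroglucinol) | Oc1cc(O)cc(O)c1 | starting material
2 | 3,5-bis(methoxymethoxy)phenol | COCOc1cc(O)cc(OCOC)c1 | intermediate
3 | [3,5-bis(methoxymethoxy)phenoxy]tri(propan-2-yl)silane | COCOc1cc(O[Si](C(C)C)(C(C)C)C(C)C)cc(OCOC)c1 | intermediate
4 | 1-bromo-3-methylbut-2-ene (prenyl bromide) | CC(C)=CCBr | starting material
5 | [2,6-bis(methoxymethoxy)-4-{[tri(propan-2-yl)silyl]oxy}phenyl]lithium | [Li]c1c(OCOC)cc(O[Si](C(C)C)(C(C)C)C(C)C)cc1OCOC | intermediate
6 | [3,5-bis(methoxymethoxy)-4-(3-methylbut-2-en-1-yl)phenoxy]tri(propan-2-yl)silane | COCOc1cc(O[Si](C(C)C)(C(C)C)C(C)C)cc(OCOC)c1CC=C(C)C | intermediate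
7 | 3,5-bis(methoxymethoxy)-4-(3-methylbut-2-en-1-yl)phenol | COCOc1cc(O)cc(OCOC)c1CC=C(C)C | intermediate
8 | 2-bromo-3,5-bis(methoxymethoxy)-4-(3-methylbut-2-en-1-yl)phenol | COCOc1cc(O)c(Br)c(OCOC)c1CC=C(C)C | intermediate
9 | ethyl 3-(4-methoxyphenyl)-3-oxopropanoate | CCOC(=O)CC(=O)c1ccc(OC)cc1 | starting material
10 | ethyl (3R)-3-hydroxy-3-(4-methoxyphenyl)propanoate | COc1ccc([C@H](O)CC(=O)OCC)cc1 | intermediate
11 | (3R)-3-hydroxy-N-methoxy-3-(4-methoxyphenyl)-N-methylpropanamide | COc1ccc([C@H](O)CC(=O)N(C)OC)cc1 | intermediate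
12 | (3S)-3-[2-bromo-3,5-bis(methoxymethoxy)-4-(3-methylbut-2-en-1-yl)phenoxy]-N-methoxy-3-(4-methoxyphenyl)-N-methylpropanamide | COc1ccc([C@H](CC(=O)N(C)OC)Oc2cc(OCOC)c(CC=C(C)C)c(OCOC)c2Br)cc1 | intermediate
13 | aryllithium of 12 (lithium in place of bromine at C4a) | COc1ccc([C@H](CC(=O)N(C)OC)Oc2cc(OCOC)c(CC=C(C)C)c(OCOC)c2[Li])cc1 | intermediate
14 | lithium (2S)-4-[methoxy(methyl)amino]-5,7-bis(methoxymethoxy)-2-(4-methoxyphenyl)-6-(3-methylbut-2-en-1-yl)-3,4-dihydro-2H-chromen-4-olate (C4 epimers) | COc1ccc([C@@H]2CC(O[Li])(N(C)OC)c3c(cc(OCOC)c(CC=C(C)C)c3OCOC)O2)cc1 | intermediate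
15 | (2S)-5,7-bis(methoxymethoxy)-2-(4-methoxyphenyl)-6-(3-methylbut-2-en-1-yl)-2,3-dihydro-4H-chromen-4-one | COc1ccc([C@@H]2CC(=O)c3c(cc(OCOC)c(CC=C(C)C)c3OCOC)O2)cc1 | intermediate
16 | (2S)-5,7-dihydroxy-2-(4-methoxyphenyl)-6-(3-methylbut-2-en-1-yl)-2,3-dihydro-4H-chromen-4-one | COc1ccc([C@@H]2CC(=O)c3c(cc(O)c(CC=C(C)C)c3O)O2)cc1 | target

**Step count**

Total: 10 steps. Longest linear sequence: 8 steps (1, 2, 3, 4, 5, 8, 9, 10 from phloroglucinol); steps 6 and 7 form the side branch that joins at step 8.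

**Steps most likely to fail and their fallbacks**

Step 8. The oxyphosphonium intermediate may ionise at the p-methoxybenzylic carbon, which would erode the configuration at C2, or undergo β-elimination across C2–C3 in place of substitution. The fallback sets out from 8 and comes back at 12, and forms the C2–O1 bond under catalyst control instead. Commercial (E)-4-methoxycinnamyl alcohol is converted with methyl chloroformate and pyridine into (E)-3-(4-methoxyphenyl)prop-2-en-1-yl methyl carbonate F1. Iridium-catalysed asymmetric allylic etherification of 8 with F1 ([Ir(cod)Cl]2, BINOL-derived phosphoramidite ligand, base, THF, rt), with the ligand enantiomer chosen for the (S)-ether, should give the branched ether 2-bromo-1-{[(1S)-1-(4-methoxyphenyl)prop-2-en-1-yl]oxy}-3,5-bis(methoxymethoxy)-4-(3-methylbut-2-en-1-yl)benzene F2. 9-BBN should add only to the terminal alkene to give 9-{(3S)-3-[2-bromo-3,5-bis(methoxymethoxy)-4-(3-methylbut-2-en-1-yl)phenoxy]-3-(4-methoxyphenyl)propyl}-9-borabicyclo[3.3.1]nonane F3, which is oxidised in the same flask (NaOH, H2O2) to (3S)-3-[2-bromo-3,5-bis(methoxymethoxy)-4-(3-methylbut-2-en-1-yl)phenoxy]-3-(4-methoxyphenyl)propan-1-ol F4. TEMPO with PhI(OAc)2 in aqueous MeCN takes the alcohol to (3S)-3-[2-bromo-3,5-bis(methoxymethoxy)-4-(3-methylbut-2-en-1-yl)phenoxy]-3-(4-methoxyphenyl)propanoic acid F5, and coupling with MeNHOMe·HCl (EDC, i-Pr2NEt, CH2Cl2) gives 12.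

Step 9. A proton may pass from the C3 methylene to the aryllithium, followed by loss of the aryloxide, or the alkyllithium may attack the amide before exchange. The fallback sets out from 7 and comes back at 15, and closes the same bond through a non-basic organochromium species. N-Iodosuccinimide (CH2Cl2, −78 °C) gives 2-iodo-3,5-bis(methoxymethoxy)-4-(3-methylbut-2-en-1-yl)phenol F6. Mitsunobu etherification with 11, as in step 8, gives (3S)-3-[2-iodo-3,5-bis(methoxymethoxy)-4-(3-methylbut-2-en-1-yl)phenoxy]-N-methoxy-3-(4-methoxyphenyl)-N-methylpropanamide F7. i-Bu2AlH (THF, −78 °C) reduces the amide to (3S)-3-[2-iodo-3,5-bis(methoxymethoxy)-4-(3-methylbut-2-en-1-yl)phenoxy]-3-(4-methoxyphenyl)propanal F8. An intramolecular Nozaki–Hiyama–Kishi reaction (CrCl2 in excess, catalytic NiCl2, DMF, rt) should give (2S)-5,7-bis(methoxymethoxy)-2-(4-methoxyphenyl)-6-(3-methylbut-2-en-1-yl)-3,4-dihydro-2H-chromen-4-ol F9 as both C4 epimers, and Dess–Martin oxidation (NaHCO3, CH2Cl2) converges them on 15.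

Step 10. Once freed, the C5 or C7 hydroxyl may add to the protonated prenyl double bond, or slow cleavage of the C7 ether may force harsher acid that endangers C2. The fallback sets out from 3 and comes back at 16; it keeps the trisubstituted double bond out of the acid step by carrying an allyl group and converting it to prenyl last. Aryllithium 5, made from 3 as in step 3, is quenched with allyl bromide to give [3,5-bis(methoxymethoxy)-4-(prop-2-en-1-yl)phenoxy]tri(propan-2-yl)silane F10. The conditions of steps 4 and 5 give 3,5-bis(methoxymethoxy)-4-(prop-2-en-1-yl)phenol F11 and then 2-bromo-3,5-bis(methoxymethoxy)-4-(prop-2-en-1-yl)phenol F12. Mitsunobu etherification with 11 gives (3S)-3-[2-bromo-3,5-bis(methoxymethoxy)-4-(prop-2-en-1-yl)phenoxy]-N-methoxy-3-(4-methoxyphenyl)-N-methylpropanamide F13. The conditions of step 9 lead through the aryllithium of F13 F14 and the lithium hemiaminal lithium (2S)-4-[methoxy(methyl)amino]-5,7-bis(methoxymethoxy)-2-(4-methoxyphenyl)-6-(prop-2-en-1-yl)-3,4-dihydro-2H-chromen-4-olate F15 to (2S)-5,7-bis(methoxymethoxy)-2-(4-methoxyphenyl)-6-(prop-2-en-1-yl)-2,3-dihydro-4H-chromen-4-one F16. Methanolic HCl, to which the terminal alkene is inert, gives (2S)-5,7-dihydroxy-2-(4-methoxyphenyl)-6-(prop-2-en-1-yl)-2,3-dihydro-4H-chromen-4-one F17. Cross-metathesis with 2-methylbut-2-ene (second-generation Grubbs catalyst, CH2Cl2, 40 °C) then gives 16.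

Further compounds

F1 | step 8 | (E)-3-(4-methoxyphenyl)prop-2-en-1-yl methyl carbonate | COC(=O)OC/C=C/c1ccc(OC)cc1
F2 | step 8 | 2-bromo-1-{[(1S)-1-(4-methoxyphenyl)prop-2-en-1-yl]oxy}-3,5-bis(methoxymethoxy)-4-(3-methylbut-2-en-1-yl)benzene | COc1ccc([C@H](C=C)Oc2cc(OCOC)c(CC=C(C)C)c(OCOC)c2Br)cc1
F3 | step 8 | 9-{(3S)-3-[2-bromo-3,5-bis(methoxymethoxy)-4-(3-methylbut-2-en-1-yl)phenoxy]-3-(4-methoxyphenyl)propyl}-9-borabicyclo[3.3.1]nonane | COc1ccc([C@H](CCB2C3CCCC2CCC3)Oc4cc(OCOC)c(CC=C(C)C)c(OCOC)c4Br)cc1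
F4 | step 8 | (3S)-3-[2-bromo-3,5-bis(methoxymethoxy)-4-(3-methylbut-2-en-1-yl)phenoxy]-3-(4-methoxyphenyl)propan-1-ol | COc1ccc([C@H](CCO)Oc2cc(OCOC)c(CC=C(C)C)c(OCOC)c2Br)cc1
F5 | step 8 | (3S)-3-[2-bromo-3,5-bis(methoxymethoxy)-4-(3-methylbut-2-en-1-yl)phenoxy]-3-(4-methoxyphenyl)propanoic acid | COc1ccc([C@H](CC(=O)O)Oc2cc(OCOC)c(CC=C(C)C)c(OCOC)c2Br)cc1
F6 | step 9 | 2-iodo-3,5-bis(methoxymethoxy)-4-(3-methylbut-2-en-1-yl)phenol | COCOc1cc(O)c(I)c(OCOC)c1CC=C(C)C
F7 | step 9 | (3S)-3-[2-iodo-3,5-bis(methoxymethoxy)-4-(3-methylbut-2-en-1-yl)phenoxy]-N-methoxy-3-(4-methoxyphenyl)-N-methylpropanamide | COc1ccc([C@H](CC(=O)N(C)OC)Oc2cc(OCOC)c(CC=C(C)C)c(OCOC)c2I)cc1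
F8 | step 9 | (3S)-3-[2-iodo-3,5-bis(methoxymethoxy)-4-(3-methylbut-2-en-1-yl)phenoxy]-3-(4-methoxyphenyl)propanal | COc1ccc([C@H](CC=O)Oc2cc(OCOC)c(CC=C(C)C)c(OCOC)c2I)cc1
F9 | step 9 | (2S)-5,7-bis(methoxymethoxy)-2-(4-methoxyphenyl)-6-(3-methylbut-2-en-1-yl)-3,4-dihydro-2H-chromen-4-ol (C4 epimers) | COc1ccc([C@@H]2CC(O)c3c(cc(OCOC)c(CC=C(C)C)c3OCOC)O2)cc1
F10 | step 10 | [3,5-bis(methoxymethoxy)-4-(prop-2-en-1-yl)phenoxy]tri(propan-2-yl)silane | C=CCc1c(OCOC)cc(O[Si](C(C)C)(C(C)C)C(C)C)cc1OCOC
F11 | step 10 | 3,5-bis(methoxymethoxy)-4-(prop-2-en-1-yl)phenol | C=CCc1c(OCOC)cc(O)cc1OCOC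
F12 | step 10 | 2-bromo-3,5-bis(methoxymethoxy)-4-(prop-2-en-1-yl)phenol | COCOc1cc(O)c(Br)c(OCOC)c1CC=C
F13 | step 10 | (3S)-3-[2-bromo-3,5-bis(methoxymethoxy)-4-(prop-2-en-1-yl)phenoxy]-N-methoxy-3-(4-methoxyphenyl)-N-methylpropanamide | COc1ccc([C@H](CC(=O)N(C)OC)Oc2cc(OCOC)c(CC=C)c(OCOC)c2Br)cc1
F14 | step 10 | aryllithium of F13 (lithium in place of bromine) | COc1ccc([C@H](CC(=O)N(C)OC)Oc2cc(OCOC)c(CC=C)c(OCOC)c2[Li])cc1
F15 | step 10 | lithium (2S)-4-[methoxy(methyl)amino]-5,7-bis(methoxymethoxy)-2-(4-methoxyphenyl)-6-(prop-2-en-1-yl)-3,4-dihydro-2H-chromen-4-olate (C4 epimers) | COc1ccc([C@@H]2CC(O[Li])(N(C)OC)c3c(cc(OCOC)c(CC=C)c3OCOC)O2)cc1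
F16 | step 10 | (2S)-5,7-bis(methoxymethoxy)-2-(4-methoxyphenyl)-6-(prop-2-en-1-yl)-2,3-dihydro-4H-chromen-4-one | COc1ccc([C@@H]2CC(=O)c3c(cc(OCOC)c(CC=C)c3OCOC)O2)cc1
F17 | step 10 | (2S)-5,7-dihydroxy-2-(4-methoxyphenyl)-6-(prop-2-en-1-yl)-2,3-dihydro-4H-chromen-4-one | COc1ccc([C@@H]2CC(=O)c3c(cc(O)c(CC=C)c3O)O2)cc1
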